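A direct plan would grow the open chain by three catalyst-controlled vinylogous Mukaiyama aldol additions of a prenal-derived silyl dienol ether to a 4-oxo-2-(borylmethyl)but-2-enoate. It would then close the 14-membered ring at C1–C2 by thermal intramolecular allylboration of seco enal A1 to hydroxy ester A2, and form the lactone with inversion at C2 through allylic mesylate A3.
Its weakest steps would be:
(1) the ring-closing allylboration, because a deactivated 2-carboalkoxy allylboronate adding over days at high dilution has no close model, and C1 would rest on one remote acetoxy centre;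
(2) the lactonisation with inversion, because the activated C2 is allylic, so ionisation, allylic transposition and elimination would compete with backside attack;
(3) the carrying of the allylboronate through an acetal hydrolysis and three aldol additions run with half an equivalent of a boron Lewis acid, which would add fragility without adding complexity.

The C14–C1–C2 triad is read as a 2,3-epoxy alcohol: C2–O, a trans C1–C14 epoxide, and a C15 nucleophile hung on the C2 oxygen. A matched Sharpless epoxidation of a bis-allylic alcohol sets C1 and C14 from C2. The phosphonoacetate of that alcohol then closes the lactone ring by 5-exo attack on C1 (C1–C15 bond, inversion, C14–O freed), and olefination with formaldehyde installs C17 in the same flask. The lactone thus precedes the macrocycle, C2–O is never broken, no allylmetal closes the ring, no boron is carried along, and the 14-membered ring is closed last at C6–C7, where only the free carbinol is created.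

Key step: step 11

Remarks on the chemistry (assumptions):
- C1–C17 in the text are cembrane locants of the target (ring C1–C14, lactone carbons C15–C17); chain locants are used only inside names.
- Compounds 1, 6, 12, 14 and 21 are taken as commercial.
- The facial sense of the catalysts in steps 3 and 8 is taken from their behaviour with simple aldehydes.

Step 1
Reactants: 1 pent-1-en-4-yne
Product: 3 (1E)-1-iodo-2-methylpenta-1,4-diene, via alkenylalane 2 (not isolated)
Conditions: Me3Al (2.5 equiv), Cp2ZrCl2 (25 mol%), CH2Cl2, 0 °C → rt; then I2, THF, −30 °C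
Reagents that add atoms: trimethylaluminium, C[Al](C)C; iodine, II
Why: Negishi carboalumination adds methyl and aluminium syn across the terminal alkyne with methyl on the internal carbon, and iodinolysis with retention should give the (E)-iodide while the terminal alkene stays inert.

Step 2
Reactants: 3 (1E)-1-iodo-2-methylpenta-1,4-diene
Product: 5 (2E)-3-methylhexa-2,5-dienal, via alkenyllithium 4 (not isolated)
Conditions: t-BuLi (2.0 equiv), Et2O, −78 °C; then DMF, −78 → 0 °C; aq. NH4Cl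
Reagents that add atoms: N,N-dimethylformamide, CN(C)C=O
Why: lithium–iodine exchange with retention of alkene geometry followed by formylation of the alkenyllithium should give the (E)-enal, which is used at once because the skipped diene can slip into conjugation.

Step 3
Reactants: 5 (2E)-3-methylhexa-2,5-dienal; 6 allenylboronic acid pinacol ester
Product: 8 (4S,5E)-6-methylnona-5,8-dien-1-yn-4-ol, via pinacol borate 7 (not isolated)
Conditions: (S)-3,3′-bis(2,4,6-triisopropylphenyl)-1,1′-binaphthyl-2,2′-diyl hydrogen phosphate [(S)-TRIP, 5 mol%], 4 Å MS, toluene, −20 °C; aq. NaHCO3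
Reagents that add atoms: none
Why: chiral phosphoric acid-catalysed asymmetric propargylation, in which the activated allenylboronate adds through its γ-carbon in a closed six-membered transition state to the Si face of the enal, should set C10 as S (C4 of this chain) by catalyst control.

Step 4
Reactants: 8 (4S,5E)-6-methylnona-5,8-dien-1-yn-4-ol
Product: 10 (1E,4S,5E)-1-iodo-2,6-dimethylnona-1,5,8-trien-4-ol, via alkenylalane 9 (not isolated)
Conditions: Me3Al (3.5 equiv), Cp2ZrCl2 (50 mol%), CH2Cl2, 0 °C → rt; then I2, THF, −30 °C; aq. Rochelle salt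
Reagents that add atoms: trimethylaluminium, C[Al](C)C; iodine, II
Why: Negishi carboalumination–iodination of the homopropargylic aluminium alkoxide should give the (E)-alkenyl iodide (C7=C8 with its methyl) without touching the two alkenes or the C10 centre.

Step 5
Reactants: 10 (1E,4S,5E)-1-iodo-2,6-dimethylnona-1,5,8-trien-4-ol
Product: 11 (1E,4S,5E)-1-iodo-2,6-dimethylnona-1,5,8-trien-4-yl acetate
Conditions: Ac2O, pyridine, DMAP (cat.), CH2Cl2, 0 °C
Reagents that add atoms: acetic anhydride, CC(=O)OC(C)=O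
Why: DMAP-catalysed O-acylation installs the C10 acetate of the target with no change at the stereocentre.

Step 6
Reactants: 11 (1E,4S,5E)-1-iodo-2,6-dimethylnona-1,5,8-trien-4-yl acetate; 12 (2E)-but-2-enal
Product: 13 (2E,5E,7S,9E)-10-iodo-5,9-dimethyl-1-oxodeca-2,5,9-trien-7-yl acetate
Conditions: 12 (5 equiv), second-generation Hoveyda–Grubbs catalyst (5 mol%), CH2Cl2, 40 °C
Reagents that add atoms: none
Why: olefin cross-metathesis of the only monosubstituted alkene with crotonaldehyde should give the (E)-enal (C2, C1=C14), the trisubstituted alkene and the iodoalkene being too hindered to enter the catalytic cycle.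

Step 7
Reactants: 14 tert-butyl(but-3-yn-1-yloxy)dimethylsilane
Product: 16 tert-butyl{[(3E)-4-iodo-3-methylbut-3-en-1-yl]oxy}dimethylsilane, via alkenylalane 15 (not isolated)
Conditions: Me3Al (2.5 equiv), Cp2ZrCl2 (25 mol%), CH2Cl2, 0 °C → rt; then I2, THF, −30 °C
Reagents that add atoms: trimethylaluminium, C[Al](C)C; iodine, II
Why: Negishi carboalumination–iodination gives the (E)-alkenyl iodide that carries C3–C6 and the C4 methyl.

Step 8
Reactants: 16 tert-butyl{[(3E)-4-iodo-3-methylbut-3-en-1-yl]oxy}dimethylsilane; 13 (2E,5E,7S,9E)-10-iodo-5,9-dimethyl-1-oxodeca-2,5,9-trien-7-yl acetate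
Product: 19 (1E,4S,5E,8E,10R,11E)-14-[(tert-butyldimethylsilyl)oxy]-10-hydroxy-1-iodo-2,6,12-trimethyltetradeca-1,5,8,11-tetraen-4-yl acetate, via alkenyllithium 17 (not isolated), via bis(alkenyl)zinc 18 (not isolated)
Conditions: 16 (2.4 equiv), t-BuLi (4.8 equiv), Et2O, −78 °C; ZnBr2 (1.2 equiv), −78 → 0 °C; then (2S)-(−)-3-exo-(morpholino)isoborneol [(−)-MIB, 10 mol%], N,N,N′,N′-tetraethylethylenediamine, 13 (1.0 equiv), hexanes/toluene, −10 °C
Reagents that add atoms: none
Why: amino alcohol-catalysed enantioselective 1,2-addition of an alkenylzinc to an enal forms the C2–C3 bond and should deliver the alkenyl group to the Si face, setting C2 (10R here, the arrangement that becomes 2S once C1 bears oxygen); zinc tolerates the acetate and the second alkenyl iodide.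

Step 9
Reactants: 19 (1E,4S,5E,8E,10R,11E)-14-[(tert-butyldimethylsilyl)oxy]-10-hydroxy-1-iodo-2,6,12-trimethyltetradeca-1,5,8,11-tetraen-4-yl acetate
Product: 20 (1E,4S,5E,8S,9S,10S,11E)-14-[(tert-butyldimethylsilyl)oxy]-8,9-epoxy-10-hydroxy-1-iodo-2,6,12-trimethyltetradeca-1,5,11-trien-4-yl acetate
Conditions: Ti(OiPr)4 (20 mol%), L-(+)-diethyl tartrate (24 mol%), t-BuOOH (1.5 equiv, decane), 4 Å MS, CH2Cl2, −20 °C
Reagents that add atoms: tert-butyl hydroperoxide, CC(C)(C)OO
Why: Sharpless asymmetric epoxidation in its matched sense: with L-(+)-tartrate the C2 carbinol directs oxygen to one face of the (E)-C1=C14 alkene and gives the erythro epoxy alcohol, which sets C14 (S) and C1; the C3=C4 alkene is mismatched with this tartrate and slowed by its cis methyl group.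

Step 10
Reactants: 20 (1E,4S,5E,8S,9S,10S,11E)-14-[(tert-butyldimethylsilyl)oxy]-8,9-epoxy-10-hydroxy-1-iodo-2,6,12-trimethyltetradeca-1,5,11-trien-4-yl acetate; 21 (diethoxyphosphoryl)acetic acid
Product: 22 (1E,4S,5E,8S,9R,10S,11E)-4-acetoxy-14-[(tert-butyldimethylsilyl)oxy]-8,9-epoxy-1-iodo-2,6,12-trimethyltetradeca-1,5,11-trien-10-yl (diethoxyphosphoryl)acetate
Conditions: 21 (1.5 equiv), DCC, DMAP (cat.), CH2Cl2, 0 °C → rt
Reagents that add atoms: none
Why: Steglich esterification hangs the future C15–C16 unit on the C2 oxygen under neutral conditions that leave the epoxide intact (the descriptor at chain C9 changes by priority only).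

Step 11
Reactants: 22 (1E,4S,5E,8S,9R,10S,11E)-4-acetoxy-14-[(tert-butyldimethylsilyl)oxy]-8,9-epoxy-1-iodo-2,6,12-trimethyltetradeca-1,5,11-trien-10-yl (diethoxyphosphoryl)acetate
Product: 24 (1E,4S,5E,8S)-8-hydroxy-1-iodo-2,6-dimethyl-8-[(2S,3S)-2-{(1E)-4-[(tert-butyldimethylsilyl)oxy]-2-methylbut-1-en-1-yl}-4-methylidene-5-oxooxolan-3-yl]octa-1,5-dien-4-yl acetate, via phosphono lactone 23 (not isolated)
Conditions: NaN(SiMe3)2 (1.0 equiv), THF, −78 → 40 °C; then (CH2O)n, THF, rt → 40 °C
Reagents that add atoms: formaldehyde (from paraformaldehyde), C=O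
Why: Proposed new method: the sodium phosphonoacetate enolate held on the C2 oxygen should attack the adjacent epoxide carbon C1 from the rear in a 5-exo-tet closure (C1–C15 bond) that forms the lactone ring and frees the C14 alkoxide; proton transfer from the more acidic C15–H then gives the phosphonate carbanion, which undergoes Horner–Wadsworth–Emmons olefination with formaldehyde to place the C15=C17 methylene. The closest known reactions are the intermolecular opening of epoxides by sodium phosphonoacetate to α-phosphono-γ-lactones that are methylenated with formaldehyde, and the 5-exo delivery of tethered nucleophiles to C2 of 2,3-epoxy alcohol carbamates. C1 is set by inversion at the Sharpless epoxide carbon (1S), C14 keeps the epoxide oxygen with retention (14S) and C2 is untouched, so the erythro trans-epoxide maps onto the trans-fused lactone with the C14 oxygen anti to C15; the C15 centre of 23 is erased by the olefination. The step needs 5-exo attack over 6-endo attack at C14 and C- over O-alkylation: the collinear backside approach within a five-membered transition state and the soft carbanion should secure both, and one equivalent of base leaves no free alkoxide to move the acyl group to O14.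

Step 12
Reactants: 24 (1E,4S,5E,8S)-8-hydroxy-1-iodo-2,6-dimethyl-8-[(2S,3S)-2-{(1E)-4-[(tert-butyldimethylsilyl)oxy]-2-methylbut-1-en-1-yl}-4-methylidene-5-oxooxolan-3-yl]octa-1,5-dien-4-yl acetate
Product: 25 (1E,4S,5E,8S)-8-[(2S,3S)-2-{(1E)-4-[(tert-butyldimethylsilyl)oxy]-2-methylbut-1-en-1-yl}-4-methylidene-5-oxooxolan-3-yl]-1-iodo-2,6-dimethylocta-1,5-diene-4,8-diyl diacetate
Conditions: Ac2O, pyridine, DMAP (cat.), CH2Cl2, 0 °C
Reagents that add atoms: acetic anhydride, CC(=O)OC(C)=O
Why: DMAP-catalysed O-acylation caps the C14 hydroxyl as the acetate of the target before any base can move the lactone to O14.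

Step 13
Reactants: 25 (1E,4S,5E,8S)-8-[(2S,3S)-2-{(1E)-4-[(tert-butyldimethylsilyl)oxy]-2-methylbut-1-en-1-yl}-4-methylidene-5-oxooxolan-3-yl]-1-iodo-2,6-dimethylocta-1,5-diene-4,8-diyl diacetate
Product: 26 (1E,4S,5E,8S)-8-{(2S,3S)-2-[(1E)-4-hydroxy-2-methylbut-1-en-1-yl]-4-methylidene-5-oxooxolan-3-yl}-1-iodo-2,6-dimethylocta-1,5-diene-4,8-diyl diacetate
Conditions: HF·pyridine, pyridine, THF, 0 °C → rt
Reagents that add atoms: none
Why: buffered fluoride-mediated desilylation frees the primary C6 hydroxyl without touching the acetates, the α-methylene lactone or the alkenyl iodide.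

Step 14
Reactants: 26 (1E,4S,5E,8S)-8-{(2S,3S)-2-[(1E)-4-hydroxy-2-methylbut-1-en-1-yl]-4-methylidene-5-oxooxolan-3-yl}-1-iodo-2,6-dimethylocta-1,5-diene-4,8-diyl diacetate
Product: 27 (1E,4S,5E,8S)-1-iodo-2,6-dimethyl-8-{(2S,3S)-2-[(1E)-2-methyl-4-oxobut-1-en-1-yl]-4-methylidene-5-oxooxolan-3-yl}octa-1,5-diene-4,8-diyl diacetate
Conditions: Dess–Martin periodinane, NaHCO3, CH2Cl2, 0 °C; used directly
Reagents that add atoms: none
Why: buffered Dess–Martin oxidation gives the β,γ-unsaturated C6 aldehyde under neutral conditions, so the C3=C4 alkene should not move into conjugation before the next step.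

Step 15
Reactants: 27 (1E,4S,5E,8S)-1-iodo-2,6-dimethyl-8-{(2S,3S)-2-[(1E)-2-methyl-4-oxobut-1-en-1-yl]-4-methylidene-5-oxooxolan-3-yl}octa-1,5-diene-4,8-diyl diacetate
Product: 28 (1S,2S,3E,6S,7E,10S,11E,14S)-10,14-diacetoxy-6-hydroxycembra-3,7,11,15(17)-tetraen-16,2-olide (CNP0418981.1)
Conditions: CrCl2 (8 equiv), NiCl2 (2 mol%), chiral oxazoline sulfonamide ligand (8.8 equiv), Et3N (8.8 equiv), THF, 0.002 M, rt; aq. sodium serinate
Reagents that add atoms: none
Why: Nozaki–Hiyama–Kishi reaction: the alkenyl iodide is passed by nickel to chromium with retention of geometry and the alkenylchromium adds to the C6 aldehyde at high dilution, closing the 14-membered ring at C6–C7 and forming the free C6 carbinol, with the ligand enantiomer chosen to direct attack to the Re face (6S); esters, the lactone and the exocyclic alkene are tolerated.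

**Compound list**

1 | pent-1-en-4-yne | C#CCC=C | starting material
2 | dimethyl[(1E)-2-methylpenta-1,4-dien-1-yl]alane | C[Al](C)/C=C(\C)CC=C | intermediate
3 | (1E)-1-iodo-2-methylpenta-1,4-diene | I/C=C(\C)CC=C | intermediate
4 | [(1E)-2-methylpenta-1,4-dien-1-yl]lithium | [Li]/C=C(\C)CC=C | intermediate
5 | (2E)-3-methylhexa-2,5-dienal | O=C/C=C(\C)CC=C | intermediate
6 | allenylboronic acid pinacol ester (4,4,5,5-tetramethyl-2-(propa-1,2-dien-1-yl)-1,3,2-dioxaborolane) | C=C=CB1OC(C)(C)C(C)(C)O1 | starting material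
7 | 4,4,5,5-tetramethyl-2-{[(4S,5E)-6-methylnona-5,8-dien-1-yn-4-yl]oxy}-1,3,2-dioxaborolane | C#CC[C@H](OB1OC(C)(C)C(C)(C)O1)/C=C(\C)CC=C | intermediate
8 | (4S,5E)-6-methylnona-5,8-dien-1-yn-4-ol | C#CC[C@H](O)/C=C(\C)CC=C | intermediate
9 | dimethylaluminium (1E,4S,5E)-1-(dimethylalumanyl)-2,6-dimethylnona-1,5,8-trien-4-olate | C[Al](C)/C=C(\C)C[C@H](O[Al](C)C)/C=C(\C)CC=C | intermediate
10 | (1E,4S,5E)-1-iodo-2,6-dimethylnona-1,5,8-trien-4-ol | I/C=C(\C)C[C@H](O)/C=C(\C)CC=C | intermediate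
11 | (1E,4S,5E)-1-iodo-2,6-dimethylnona-1,5,8-trien-4-yl acetate | I/C=C(\C)C[C@H](OC(C)=O)/C=C(\C)CC=C | intermediate
12 | (2E)-but-2-enal (crotonaldehyde) | C/C=C/C=O | starting material
13 | (2E,5E,7S,9E)-10-iodo-5,9-dimethyl-1-oxodeca-2,5,9-trien-7-yl acetate | I/C=C(\C)C[C@H](OC(C)=O)/C=C(\C)C/C=C/C=O | intermediate
14 | tert-butyl(but-3-yn-1-yloxy)dimethylsilane | C#CCCO[Si](C)(C)C(C)(C)C | starting material
15 | {(1E)-4-[(tert-butyldimethylsilyl)oxy]-2-methylbut-1-en-1-yl}dimethylalane | C[Al](C)/C=C(\C)CCO[Si](C)(C)C(C)(C)C | intermediate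
16 | tert-butyl{[(3E)-4-iodo-3-methylbut-3-en-1-yl]oxy}dimethylsilane | I/C=C(\C)CCO[Si](C)(C)C(C)(C)C | intermediate
17 | {(1E)-4-[(tert-butyldimethylsilyl)oxy]-2-methylbut-1-en-1-yl}lithium | [Li]/C=C(\C)CCO[Si](C)(C)C(C)(C)C | intermediate
18 | bis{(1E)-4-[(tert-butyldimethylsilyl)oxy]-2-methylbut-1-en-1-yl}zinc | CC(C)(C)[Si](C)(C)OCC/C(C)=C/[Zn]/C=C(\C)CCO[Si](C)(C)C(C)(C)C | intermediate
19 | (1E,4S,5E,8E,10R,11E)-14-[(tert-butyldimethylsilyl)oxy]-10-hydroxy-1-iodo-2,6,12-trimethyltetradeca-1,5,8,11-tetraen-4-yl acetate | I/C=C(\C)C[C@H](OC(C)=O)/C=C(\C)C/C=C/[C@@H](O)/C=C(\C)CCO[Si](C)(C)C(C)(C)C | intermediate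
20 | (1E,4S,5E,8S,9S,10S,11E)-14-[(tert-butyldimethylsilyl)oxy]-8,9-epoxy-10-hydroxy-1-iodo-2,6,12-trimethyltetradeca-1,5,11-trien-4-yl acetate | I/C=C(\C)C[C@H](OC(C)=O)/C=C(\C)C[C@@H]1O[C@H]1[C@@H](O)/C=C(\C)CCO[Si](C)(C)C(C)(C)C | intermediate
21 | (diethoxyphosphoryl)acetic acid | OC(=O)CP(=O)(OCC)OCC | starting material
22 | (1E,4S,5E,8S,9R,10S,11E)-4-acetoxy-14-[(tert-butyldimethylsilyl)oxy]-8,9-epoxy-1-iodo-2,6,12-trimethyltetradeca-1,5,11-trien-10-yl (diethoxyphosphoryl)acetate | I/C=C(\C)C[C@H](OC(C)=O)/C=C(\C)C[C@@H]1O[C@H]1[C@@H](OC(=O)CP(=O)(OCC)OCC)/C=C(\C)CCO[Si](C)(C)C(C)(C)C | intermediate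
23 | diethyl {(4S,5S)-4-[(1S,3E,5S,7E)-5-acetoxy-1-hydroxy-8-iodo-3,7-dimethylocta-3,7-dien-1-yl]-5-{(1E)-4-[(tert-butyldimethylsilyl)oxy]-2-methylbut-1-en-1-yl}-2-oxooxolan-3-yl}phosphonate (C3 epimers; present as the sodium enolate) | CCOP(=O)(OCC)C1C(=O)O[C@@H](/C=C(\C)CCO[Si](C)(C)C(C)(C)C)[C@@H]1[C@@H](O)C/C(C)=C/[C@@H](OC(C)=O)C/C(C)=C/I | intermediate
24 | (1E,4S,5E,8S)-8-hydroxy-1-iodo-2,6-dimethyl-8-[(2S,3S)-2-{(1E)-4-[(tert-butyldimethylsilyl)oxy]-2-methylbut-1-en-1-yl}-4-methylidene-5-oxooxolan-3-yl]octa-1,5-dien-4-yl acetate | C=C1C(=O)O[C@@H](/C=C(\C)CCO[Si](C)(C)C(C)(C)C)[C@@H]1[C@@H](O)C/C(C)=C/[C@@H](OC(C)=O)C/C(C)=C/I | intermediate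
25 | (1E,4S,5E,8S)-8-[(2S,3S)-2-{(1E)-4-[(tert-butyldimethylsilyl)oxy]-2-methylbut-1-en-1-yl}-4-methylidene-5-oxooxolan-3-yl]-1-iodo-2,6-dimethylocta-1,5-diene-4,8-diyl diacetate | C=C1C(=O)O[C@@H](/C=C(\C)CCO[Si](C)(C)C(C)(C)C)[C@@H]1[C@@H](OC(C)=O)C/C(C)=C/[C@@H](OC(C)=O)C/C(C)=C/I | intermediate
26 | (1E,4S,5E,8S)-8-{(2S,3S)-2-[(1E)-4-hydroxy-2-methylbut-1-en-1-yl]-4-methylidene-5-oxooxolan-3-yl}-1-iodo-2,6-dimethylocta-1,5-diene-4,8-diyl diacetate | C=C1C(=O)O[C@@H](/C=C(\C)CCO)[C@@H]1[C@@H](OC(C)=O)C/C(C)=C/[C@@H](OC(C)=O)C/C(C)=C/I | intermediate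
27 | (1E,4S,5E,8S)-1-iodo-2,6-dimethyl-8-{(2S,3S)-2-[(1E)-2-methyl-4-oxobut-1-en-1-yl]-4-methylidene-5-oxooxolan-3-yl}octa-1,5-diene-4,8-diyl diacetate | C=C1C(=O)O[C@@H](/C=C(\C)CC=O)[C@@H]1[C@@H](OC(C)=O)C/C(C)=C/[C@@H](OC(C)=O)C/C(C)=C/I | intermediate
28 | (1S,2S,3E,6S,7E,10S,11E,14S)-10,14-diacetoxy-6-hydroxycembra-3,7,11,15(17)-tetraen-16,2-olide (CNP0418981.1) | C=C1C(=O)O[C@H]2/C=C(\C)C[C@H](O)/C=C(\C)C[C@H](OC(C)=O)/C=C(\C)C[C@H](OC(C)=O)[C@H]12 | target

Total step count: 15. Longest linear sequence: 14 (steps 1–6 and 8–15; step 7 is the side branch).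

**Steps most likely to fail**

Step 11 (proposed new method). The stabilised anion may open the epoxide too slowly, may attack C14 in the 6-endo mode, or the acyl group may move to the C14 oxygen once it is freed. The fallback uses known radical chemistry for the C1–C15 bond and sets out from epoxy alcohol 20. O-Propargylation (propargyl bromide, Ag2O, CH2Cl2) would give (1E,4S,5E,8S,9R,10S,11E)-14-[(tert-butyldimethylsilyl)oxy]-8,9-epoxy-1-iodo-2,6,12-trimethyl-10-(prop-2-yn-1-yloxy)tetradeca-1,5,11-trien-4-yl acetate F1. Cp2TiCl (from Cp2TiCl2 and Zn, THF), a trivalent titanium reagent, would open the epoxide homolytically at C1 with the titanium alkoxide on C14, and 5-exo-dig cyclisation of the C1 radical onto the alkyne would give (1E,4S,5E,8S)-8-hydroxy-1-iodo-2,6-dimethyl-8-[(2S,3S)-2-{(1E)-4-[(tert-butyldimethylsilyl)oxy]-2-methylbut-1-en-1-yl}-4-methylideneoxolan-3-yl]octa-1,5-dien-4-yl acetate F2. Acetylation (Ac2O, pyridine) would give (1E,4S,5E,8S)-8-[(2S,3S)-2-{(1E)-4-[(tert-butyldimethylsilyl)oxy]-2-methylbut-1-en-1-yl}-4-methylideneoxolan-3-yl]-1-iodo-2,6-dimethylocta-1,5-diene-4,8-diyl diacetate F3, and allylic oxidation of the ring O–CH2 next to the methylidene group (CrO3·2 pyridine, CH2Cl2) would come back to the route at lactone 25. In this variant C1 is set by 1,2-induction from C2 in the radical ring closure instead of by inversion.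

Step 15. Facial selectivity at C6 may be poor in the ring closure, and the β,γ-unsaturated aldehyde may isomerise into conjugation or oligomerise before it closes. The fallback sets out from aldehyde 27 and sets C6 by a reagent-controlled ketone reduction instead of in the C–C bond formation. Ligand-free Nozaki–Hiyama–Kishi closure (CrCl2, NiCl2 cat., DMSO/THF, high dilution) would give 28 together with its epimer (1S,2S,3E,6R,7E,10S,11E,14S)-10,14-diacetoxy-6-hydroxycembra-3,7,11,15(17)-tetraen-16,2-olide F4. Oxidation of the mixture (MnO2, CH2Cl2) would give the enone (1S,2S,3E,7E,10S,11E,14S)-10,14-diacetoxy-6-oxocembra-3,7,11,15(17)-tetraen-16,2-olide F5, and Corey–Bakshi–Shibata reduction ((R)-2-methyl-CBS-oxazaborolidine, catecholborane, toluene, −78 °C) would come back to the route at 28.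

Step 8. Enantioselectivity may be low, transmetalation to zinc incomplete, or an uncatalysed background addition may compete. The fallback sets out from enal 13 and iodide 16 and selects the C2 configuration by kinetic resolution instead of by catalytic addition. The zinc reagent 18 would be added with an achiral promoter (2-(dimethylamino)ethanol), giving 19 and its C2 epimer (1E,4S,5E,8E,10S,11E)-14-[(tert-butyldimethylsilyl)oxy]-10-hydroxy-1-iodo-2,6,12-trimethyltetradeca-1,5,8,11-tetraen-4-yl acetate F6 in about equal amounts. The Sharpless epoxidation of step 9 would then be run on the mixture: with L-(+)-diethyl tartrate only 19 is epoxidised quickly at C1=C14, which comes back to the route at 20, while F6 is left behind and separated (it could be returned to 19 by Mitsunobu inversion and hydrolysis).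

**Further compounds**

F1 | step 11 | (1E,4S,5E,8S,9R,10S,11E)-14-[(tert-butyldimethylsilyl)oxy]-8,9-epoxy-1-iodo-2,6,12-trimethyl-10-(prop-2-yn-1-yloxy)tetradeca-1,5,11-trien-4-yl acetate | I/C=C(\C)C[C@H](OC(C)=O)/C=C(\C)C[C@@H]1O[C@H]1[C@@H](OCC#C)/C=C(\C)CCO[Si](C)(C)C(C)(C)C
F2 | step 11 | (1E,4S,5E,8S)-8-hydroxy-1-iodo-2,6-dimethyl-8-[(2S,3S)-2-{(1E)-4-[(tert-butyldimethylsilyl)oxy]-2-methylbut-1-en-1-yl}-4-methylideneoxolan-3-yl]octa-1,5-dien-4-yl acetate | C=C1CO[C@@H](/C=C(\C)CCO[Si](C)(C)C(C)(C)C)[C@@H]1[C@@H](O)C/C(C)=C/[C@@H](OC(C)=O)C/C(C)=C/I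
F3 | step 11 | (1E,4S,5E,8S)-8-[(2S,3S)-2-{(1E)-4-[(tert-butyldimethylsilyl)oxy]-2-methylbut-1-en-1-yl}-4-methylideneoxolan-3-yl]-1-iodo-2,6-dimethylocta-1,5-diene-4,8-diyl diacetate | C=C1CO[C@@H](/C=C(\C)CCO[Si](C)(C)C(C)(C)C)[C@@H]1[C@@H](OC(C)=O)C/C(C)=C/[C@@H](OC(C)=O)C/C(C)=C/I
F4 | step 15 | (1S,2S,3E,6R,7E,10S,11E,14S)-10,14-diacetoxy-6-hydroxycembra-3,7,11,15(17)-tetraen-16,2-olide | C=C1C(=O)O[C@H]2/C=C(\C)C[C@@H](O)/C=C(\C)C[C@H](OC(C)=O)/C=C(\C)C[C@H](OC(C)=O)[C@H]12
F5 | step 15 | (1S,2S,3E,7E,10S,11E,14S)-10,14-diacetoxy-6-oxocembra-3,7,11,15(17)-tetraen-16,2-olide | C=C1C(=O)O[C@H]2/C=C(\C)CC(=O)/C=C(\C)C[C@H](OC(C)=O)/C=C(\C)C[C@H](OC(C)=O)[C@H]12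
F6 | step 8 | (1E,4S,5E,8E,10S,11E)-14-[(tert-butyldimethylsilyl)oxy]-10-hydroxy-1-iodo-2,6,12-trimethyltetradeca-1,5,8,11-tetraen-4-yl acetate | I/C=C(\C)C[C@H](OC(C)=O)/C=C(\C)C/C=C/[C@H](O)/C=C(\C)CCO[Si](C)(C)C(C)(C)C
A1 | direct plan | tert-butyl (2E,4S,6E,8S,10E,12S,14E)-4,8-diacetoxy-12-[(tert-butyldimethylsilyl)oxy]-6,10,14-trimethyl-16-oxo-2-[(4,4,5,5-tetramethyl-1,3,2-dioxaborolan-2-yl)methyl]hexadeca-2,6,10,14-tetraenoate | O=C/C=C(\C)C[C@H](O[Si](C)(C)C(C)(C)C)/C=C(\C)C[C@H](OC(C)=O)/C=C(\C)C[C@H](OC(C)=O)/C=C(\CB1OC(C)(C)C(C)(C)O1)C(=O)OC(C)(C)C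
A2 | direct plan | tert-butyl 2-[(1R,2R,3E,6S,7E,10S,11E,14S)-10,14-diacetoxy-6-[(tert-butyldimethylsilyl)oxy]-2-hydroxy-4,8,12-trimethylcyclotetradeca-3,7,11-trien-1-yl]prop-2-enoate | C=C(C(=O)OC(C)(C)C)[C@@H]1[C@H](O)/C=C(\C)C[C@H](O[Si](C)(C)C(C)(C)C)/C=C(\C)C[C@H](OC(C)=O)/C=C(\C)C[C@@H]1OC(C)=O
A3 | direct plan | 2-O-methanesulfonate of A2 (spatial arrangement unchanged) | C=C(C(=O)OC(C)(C)C)[C@@H]1[C@H](OS(C)(=O)=O)/C=C(\C)C[C@H](O[Si](C)(C)C(C)(C)C)/C=C(\C)C[C@H](OC(C)=O)/C=C(\C)C[C@@H]1OC(C)=O
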